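**Retrosynthetic overview**
1. Target 6 comes from pentamethoxyflavone 5 by chelation-controlled cleavage of the 5-O-methyl ether, which lies peri to C4=O.
2. The pyranone ring of 5 (the only ring built) comes from o-aroyloxyacetophenone 3 by Baker–Venkataraman acyl shift (C2–C3) and cyclodehydration (O1–C2).
3. Key disconnection: the aryl C8a–O1 bond of 3 is made by direct ketone-directed C–H aroyloxylation of acetophenone 1 with benzoic acid 2.
4. Ring order: rings A and B are bought intact, ring C is closed in step 2, and the 5-OH is unveiled last.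

Assumption: the target is a planar, achiral flavone with no stereocentre, so there is no configuration to set.

**Step 1**
Reactants: 1 2',4',5'-trimethoxyacetophenone; 2 2,5-dimethoxybenzoic acid
Product: 3 2-acetyl-3,5,6-trimethoxyphenyl 2,5-dimethoxybenzoate
Conditions: PhI(OAc)2 (1.5 eq), 2 (3.5 eq), PhCl, 50 °C, vacuum (−AcOH); then 1, [RuCl2(p-cymene)]2 (5 mol %), AgSbF6 (20 mol %), DCE, 80 °C
Reagents that add atoms: none
Why: Proposed new method: a ketone-directed ortho C–H aroyloxylation in which a cationic Ru(II) 2,5-dimethoxybenzoate binds the acetyl oxygen, carboxylate-assisted ruthenation (CMD) occurs at C6' (the only C–H ortho to the ketone), the iodine(III) dicarboxylate formed in the flask oxidises the five-membered ruthenacycle to Ru(IV), and aryl–O2CAr reductive elimination forms the C–O bond; the closest known chemistry is Ru(II)-catalysed amide-directed ortho-benzoxylation of anilides with arenecarboxylic acids and Ru/Pd ketone-directed ortho-hydroxylation via trifluoroacetates, and to my knowledge neither has been shown with a simple aryl ketone as sole directing group transferring an intact arenecarboxylate without TFA.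

**Step 2**
Reactants: 3 2-acetyl-3,5,6-trimethoxyphenyl 2,5-dimethoxybenzoate
Product: 5 2-(2,5-dimethoxyphenyl)-5,7,8-trimethoxy-4H-chromen-4-one, via hydroxy-diketone 4 (not isolated)
Conditions: KOtBu (2.5 eq), THF, 0 °C to rt; concentrate; then AcOH, H2SO4, 95 °C
Reagents that add atoms: none
Why: Baker–Venkataraman rearrangement (the acetyl enolate attacks the neighbouring ester carbonyl, O-to-C acyl shift) gives the o-hydroxy-1,3-diketone, and acid-catalysed cyclodehydration through its only free phenol fixes the 5,7,8-oxygenation pattern; no stereocentre is formed.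

**Step 3**
Reactants: 5 2-(2,5-dimethoxyphenyl)-5,7,8-trimethoxy-4H-chromen-4-one
Product: 6 5-hydroxy-7,8,2',5'-tetramethoxyflavone
Conditions: BCl3 (1.5 eq), CH2Cl2, −78 to 0 °C; then H2O
Reagents that add atoms: none
Why: Chelation-controlled Lewis-acid demethylation, in which boron bridges C4=O and the peri 5-OMe so chloride dealkylates only that ether and the 7-, 8-, 2'- and 5'-methoxy groups remain; no stereocentre is formed.

**Compound list**
1 | 2',4',5'-trimethoxyacetophenone | CC(=O)c1cc(OC)c(OC)cc1OC | starting material
2 | 2,5-dimethoxybenzoic acid | COc1ccc(OC)c(c1)C(=O)O | starting material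
3 | 2-acetyl-3,5,6-trimethoxyphenyl 2,5-dimethoxybenzoate | CC(=O)c1c(OC)cc(OC)c(OC)c1OC(=O)c1cc(OC)ccc1OC | intermediate
4 | 1-(2,5-dimethoxyphenyl)-3-(2-hydroxy-3,4,6-trimethoxyphenyl)propane-1,3-dione | COc1ccc(OC)c(c1)C(=O)CC(=O)c1c(O)c(OC)c(OC)cc1OC | intermediate
5 | 2-(2,5-dimethoxyphenyl)-5,7,8-trimethoxy-4H-chromen-4-one | COc1ccc(OC)c(-c2cc(=O)c3c(OC)cc(OC)c(OC)c3o2)c1 | intermediate
6 | 5-hydroxy-7,8,2',5'-tetramethoxyflavone | COc1ccc(OC)c(-c2cc(=O)c3c(O)cc(OC)c(OC)c3o2)c1 | target

**Total step count:** 3. **Longest linear sequence:** 3 (1 or 2 → 3 → 5 → 6).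

**Steps most likely to fail**

Step 1 (the proposed new C–H aroyloxylation) is the main risk. The ketone is a weak directing group without TFA, the iodine(III) reagent may acyloxylate the acetyl α-position or oxidise the electron-rich ring, and the benzoate may be oxygenated at its own ortho position. The fallback uses known chemistry, sets out from 2 and comes back at 3. Commercial 1,2,3,5-tetramethoxybenzene F1 is acetylated with AcCl/AlCl3 (Et2O, 0 °C to rt) to 2',3',4',6'-tetramethoxyacetophenone F2. F2 is not isolated, because AlCl3 cleaves the flanked ortho-methoxy group in the same flask to give 2'-hydroxy-3',4',6'-trimethoxyacetophenone F3. Acid 2 is converted with (COCl)2 and catalytic DMF into 2,5-dimethoxybenzoyl chloride F4, and F3 is acylated with F4 in pyridine with DMAP to give 3.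

Step 3 (selective 5-O-demethylation) may also cleave the crowded 8-OMe or the 2'-OMe. The fallback sets out from 5 and comes back at 6, replacing selective cleavage by selective alkylation. Excess BBr3 (CH2Cl2, −78 °C to rt) removes all five methyl groups to give 2-(2,5-dihydroxyphenyl)-5,7,8-trihydroxy-4H-chromen-4-one F8. Me2SO4 (4.2 eq) and K2CO3 in refluxing acetone under argon then methylate the four non-chelated phenols, while the 5-OH hydrogen-bonded to C4=O stays free. The polyphenol is air-sensitive in base, hence the argon.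

Step 2 (one-flask Baker–Venkataraman and cyclodehydration) may lose material to ester cleavage by base or to incomplete ring closure. The fallback sets out from 3 and comes back at 5 by the chalcone route. K2CO3 in MeOH cleaves the ester to 2'-hydroxy-3',4',6'-trimethoxyacetophenone F5 (the same structure as F3). Claisen–Schmidt condensation with commercial 2,5-dimethoxybenzaldehyde F6 (KOH, EtOH, rt) gives (E)-3-(2,5-dimethoxyphenyl)-1-(2-hydroxy-3,4,6-trimethoxyphenyl)prop-2-en-1-one F7. Catalytic I2 in DMSO at 130 °C then closes and dehydrogenates the ring to 5.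

**Further compounds**
F1 | step 1 | 1,2,3,5-tetramethoxybenzene (bought) | COc1cc(OC)c(OC)c(OC)c1
F2 | step 1 | 2',3',4',6'-tetramethoxyacetophenone (formed in the flask) | CC(=O)c1c(OC)cc(OC)c(OC)c1OC
F3 | step 1 | 2'-hydroxy-3',4',6'-trimethoxyacetophenone | CC(=O)c1c(OC)cc(OC)c(OC)c1O
F4 | step 1 | 2,5-dimethoxybenzoyl chloride | COc1ccc(OC)c(c1)C(Cl)=O
F5 | step 2 | 2'-hydroxy-3',4',6'-trimethoxyacetophenone | CC(=O)c1c(OC)cc(OC)c(OC)c1O
F6 | step 2 | 2,5-dimethoxybenzaldehyde (bought) | COc1ccc(OC)c(C=O)c1
F7 | step 2 | (E)-3-(2,5-dimethoxyphenyl)-1-(2-hydroxy-3,4,6-trimethoxyphenyl)prop-2-en-1-one | COc1ccc(OC)c(/C=C/C(=O)c2c(O)c(OC)c(OC)cc2OC)c1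
F8 | step 3 | 2-(2,5-dihydroxyphenyl)-5,7,8-trihydroxy-4H-chromen-4-one | Oc1ccc(O)c(-c2cc(=O)c3c(O)cc(O)c(O)c3o2)c1
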